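**The choice.** The target after 5.0 d was what I wanted, and the next run could be charged as Monday's, held at 0 °C through the feed and then warmed, or as Saturday's, at 20 °C throughout with the feed stretched to 6.0 d.

| flask | starting material | protic impurity | capture agent | temperature | remark | time |
|---|---|---|---|---|---|---|
| grey | 0.50 M (fed, over 3.0 d) | 0.10 M | 0.025 M | 5 °C | run made earlier |  |
| green | 0.50 M (fed, over 3.0 d) | 0.10 M | 0.038 M | 16 °C | run made earlier |  |
| Monday's | 0.50 M (fed, over 3.0 d) | 0.100 M | 0.0500 M |  | at 0 °C until 3.0 d, from then on at 20 °C | 5.0 d |
| Saturday's | 0.50 M (fed, over 6.0 d) | 0.100 M | 0.0500 M |  | at 20 °C throughout | 5.0 d |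

- grey (time / d: target / %, starting material / %): 0.250: 0.2, 4.2; 0.417: 0, 7.6; 0.625: 0, 10.5; 1.04: 2.6, 12.1; 1.67: 6.5, 14.0; 3.00: 24.1, 15.3
- green (time / h: target / %, starting material / %): 2.50: 1.4, 2.0; 5.00: 1.7, 4.1; 6.00: 0, 2.5; 12.0: 3.1, 3.2; 20.0: 6.2, 5.2; 30.0: 14.8, 3.8

(standard deviation of a reading: 1 percentage point)

- percentages count the whole charge, also what has not yet gone in

- which one finishes higher in amount of target, in percent of the starting material charged ("neither" within 2 percentage points) (Monday's / Saturday's / neither)
- amount of target at the end, in percent of the starting material charged, Monday's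
- amount of target at the end, in percent of the starting material charged, Saturday's

**The readings.** In the green run at 30.0 h, starting material read 3.8 %, far less than the 41.7 % of the charge that had gone in, so at 16 °C consumption was keeping up with the feed: dosing-controlled, in the usual term. Target read 14.8 %, about a third of what had entered. The remainder of what had entered showed as neither, so in the green run it was either still on the way or lost.

**The correction.** Monday's and Saturday's carry the same protic impurity and capture agent, so I took Monday's as the large figure and reckoned the difference alone. Saturday's feed was due to leave 16.7 % of the charge outside the flask at 5.0 d. I call this the unfed share: one minus reading time over dosing time, nil once the feed is over. For Monday's it is 0 %. To come within the margin, with all else in the two flasks equal, Saturday's had to lose 15 percentage points less to side reactions than Monday's. I saw no such saving in the readings, and any material still on the way in Saturday's would widen the gap, so I expected a gap a little above the unfed share and chose Monday's.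

**The forecast.** It also said Monday's, with 75 % for Monday's and 60 % for Saturday's, on the ground that “Saturday's has only 83 % fed by 5 d”. Its gap of 15 points was narrower than my unfed share.

**The result.** Monday's gave 77.3 % and Saturday's 58.6 %, a gap of 19 points.

    starting material + protic impurity → quenched substrate (k = 0.117 L mol⁻¹ h⁻¹, Ea = 66.0 kJ mol⁻¹)
    intermediate B ⇌ intermediate C (K = 1.40, k = 0.0159 h⁻¹, Ea = 97.0 kJ mol⁻¹, ΔH = −6.00 kJ mol⁻¹)
    capture agent + intermediate A → trapped intermediate (k = 0.104 L mol⁻¹ h⁻¹, Ea = 66.0 kJ mol⁻¹)
    intermediate B → target (k = 0.0740 h⁻¹, Ea = 81.0 kJ mol⁻¹)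
    starting material → intermediate A (k = 0.0416 h⁻¹, Ea = 81.0 kJ mol⁻¹)
    intermediate A ⇌ intermediate B (K = 0.655, k = 0.0145 h⁻¹, Ea = 93.0 kJ mol⁻¹, ΔH = −17.0 kJ mol⁻¹)
    (constants at 0 °C)

Set against the unfed share of 16.7 %, that gap leaves 2 points. Saturday's flask at 5.00 d also held 7.17 % as starting material and intermediates A, B and C. The same flask read at 12 d has an unfed share of 0 %, and its target stood at 80.1 %.

(The runs were generated by integration for an exercise; noise was put on by code.)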